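**Strategy.** The 14-membered carbocycle is opened at C11–C12. The C11=C12 alkene carries methyl C20 on C12, two atoms from the C14 oxygen, so it can be derived from a C11≡C12 cycloalkyne by hydroxyl-directed trans-hydrostannation and methyl Stille coupling. Ring-closing alkyne metathesis of a diyne with two 2-butynyl termini therefore forms the macrocycle in one operation, free of E/Z ambiguity, in the presence of the trans-fused α-methylene-γ-lactone (C1, C2, C15, C16), the C3–C4 epoxide and the C7=C8 alkene. The precursor is the seco epoxy lactone from indium allylation of pent-3-ynal with a geraniol-derived epoxy bromomethylbutenolide; O14 is silylated during metathesis.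

Key step: step 18

Remarks on the chemistry: cembrane numbering is used throughout (C1/C2 ring-fusion carbons, C3/C4 epoxide, C14 carbinol, C15/C16/C17 lactone α-carbon, carbonyl and methylene, C20 methyl on C12); O2 and the epoxide oxygen are threo, the anti-Felkin sense for carbon-nucleophile addition to the epoxy aldehyde, so C2 is set by ketone reduction; D-(−)-diethyl tartrate is taken to give the (2R,3R) epoxide as in the geraniol series.

**Step 1**
Reactants: 1 geraniol
Product: 2 geranyl tert-butyldimethylsilyl ether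
Conditions: TBSCl, imidazole, DMF, rt
Reagents that add atoms: tert-butyldimethylsilyl chloride CC(C)(C)[Si](C)(C)Cl
Why: Silyl ether protection of the primary allylic alcohol, needed because organolithium reagents follow.

**Step 2**
Reactants: 2 geranyl tert-butyldimethylsilyl ether
Product: 3 (2E,6E)-8-silyloxy-2,6-dimethylocta-2,6-dien-1-ol
Conditions: SeO2 (cat.), t-BuOOH, salicylic acid (cat.), CH2Cl2, rt
Reagents that add atoms: tert-butyl hydroperoxide CC(C)(C)OO
Why: Riley-type allylic oxidation (ene reaction then [2,3]-shift) should attack the electron-richer terminal alkene at its E-methyl group, the C2=C3 alkene being deactivated by the allylic silyloxy group.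

**Step 3**
Reactants: 3 (2E,6E)-8-silyloxy-2,6-dimethylocta-2,6-dien-1-ol
Product: 4 (2E,6E)-8-bromo-3,7-dimethylocta-2,6-dienyl tert-butyldimethylsilyl ether
Conditions: CBr4, PPh3, CH2Cl2, 0 °C
Reagents that add atoms: carbon tetrabromide BrC(Br)(Br)Br
Why: The Appel reaction converts the primary allylic alcohol into the bromide under neutral conditions without allylic transposition.

**Step 4**
Reactants: 4 allylic bromide; 5 1-(trimethylsilyl)propyne
Product: 7 (2E,6E)-3,7-dimethyl-11-(trimethylsilyl)undeca-2,6-dien-10-ynyl tert-butyldimethylsilyl ether, via 3-lithio-1-(trimethylsilyl)propyne 6 (not isolated)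
Conditions: n-BuLi, THF, −78 °C; then 4, −78 to −20 °C
Reagents that add atoms: none
Why: Propargylic lithiation followed by SN2 alkylation of the primary allylic bromide forms C9–C10, the silyl group directing coupling through the propargylic rather than the allenic terminus.

**Step 5**
Reactants: 7 silylalkyne
Product: 9 (2E,6E)-3,7-dimethyldodeca-2,6-dien-10-ynyl tert-butyldimethylsilyl ether, via lithium acetylide 8 (not isolated)
Conditions: MeLi·LiBr, THF, 0 °C to rt; then MeI, 0 °C to rt
Reagents that add atoms: iodomethane CI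
Why: Nucleophilic cleavage of the C(sp)–Si bond by methyllithium gives the lithium acetylide, whose C-methylation installs the methyl cap required for alkyne metathesis.

**Step 6**
Reactants: 9 methyl-capped enyne silyl ether
Product: 10 (2E,6E)-3,7-dimethyldodeca-2,6-dien-10-yn-1-ol
Conditions: Bu4NF, THF, 0 °C to rt
Reagents that add atoms: none
Why: Fluoride-mediated desilylation frees the allylic alcohol for directed epoxidation.

**Step 7**
Reactants: 10 dienynol
Product: 11 (2R,3R)-epoxy alcohol
Conditions: Ti(OiPr)4 (cat.), D-(−)-diethyl tartrate, t-BuOOH, 4 Å MS, CH2Cl2, −20 °C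
Reagents that add atoms: tert-butyl hydroperoxide CC(C)(C)OO
Why: Sharpless asymmetric epoxidation touches only the allylic alcohol alkene, and the D-(−)-tartrate complex delivers oxygen to the face that gives the (2R,3R) epoxide, setting C3 and C4.

**Step 8**
Reactants: 11 (2R,3R)-epoxy alcohol
Product: 12 (2S,3R)-epoxy aldehyde
Conditions: Dess–Martin periodinane, NaHCO3, CH2Cl2, 0 °C to rt
Reagents that add atoms: none
Why: Buffered Dess–Martin oxidation gives the 2,3-epoxy aldehyde without epimerisation or epoxide opening.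

**Step 9**
Reactants: 12 epoxy aldehyde; 13 ethyl propiolate
Product: 15 ethyl 4-hydroxy-4-oxiranylbut-2-ynoate as a mixture of C4 epimers, via lithium ethyl propiolate 14 (not isolated)
Conditions: LiN(SiMe3)2, THF, −78 °C; then 12, −78 °C
Reagents that add atoms: none
Why: 1,2-Addition of the lithium acetylide forms C1–C2; Felkin–Anh control is expected to favour the unwanted carbinol epimer, so both epimers are carried on and converge in the next step.

**Step 10**
Reactants: 15 hydroxy ynoate (epimer mixture)
Product: 16 ethyl 4-oxo-4-oxiranylbut-2-ynoate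
Conditions: Dess–Martin periodinane, NaHCO3, CH2Cl2, 0 °C
Reagents that add atoms: none
Why: Dess–Martin oxidation of the propargylic alcohol erases the uncontrolled carbinol centre under non-basic conditions tolerated by the ynoate and the epoxide.

**Step 11**
Reactants: 16 epoxy ynone
Product: 17 ethyl (4S)-4-hydroxy-4-oxiranylbut-2-ynoate
Conditions: (R)-2-methyl-CBS-oxazaborolidine, catecholborane, toluene, −78 °C
Reagents that add atoms: none
Why: Corey–Bakshi–Shibata reduction should deliver hydride anti to the epoxide C–O bond (Felkin–Anh, no chelation), and the (R)-catalyst, reading the oxiranyl group as the larger substituent, reinforces that face to give the threo (S) carbinol at C2.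

**Step 12**
Reactants: 17 (4S)-hydroxy ynoate
Product: 20 (5S)-3-iodo-5-oxiranylfuran-2(5H)-one, via α-stannyl hydroxy enoate 18 (not isolated), via α-stannyl butenolide 19 (not isolated)
Conditions: PdCl2(PPh3)2 (cat.), Bu3SnH, THF, 0 °C; PPTS (cat.), rt; then I2, CH2Cl2, 0 °C
Reagents that add atoms: iodine II
Why: Palladium-catalysed syn-hydrostannation should be selective for the ynoate over the dialkylalkyne and place tin α to the ester, the cis γ-hydroxy ester lactonises, and iododestannylation proceeds with retention.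

**Step 13**
Reactants: 20 α-iodobutenolide
Product: 21 (5S)-3-(hydroxymethyl)-5-oxiranylfuran-2(5H)-one
Conditions: Pd(PPh3)4 (cat.), Bu3SnCH2OH, dioxane, 80 °C
Reagents that add atoms: (tributylstannyl)methanol OC[Sn](CCCC)(CCCC)CCCC
Why: Stille coupling of the alkenyl iodide with the hydroxymethylstannane installs C17 under neutral conditions that spare the base-sensitive γ-epoxy butenolide.

**Step 14**
Reactants: 21 hydroxymethyl butenolide
Product: 22 (5S)-3-(bromomethyl)-5-oxiranylfuran-2(5H)-one
Conditions: CBr4, PPh3, CH2Cl2, 0 °C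
Reagents that add atoms: carbon tetrabromide BrC(Br)(Br)Br
Why: The Appel reaction gives the allylic bromide without base, which would otherwise open the epoxide through the acidic γ-position.

**Step 15**
Reactants: 23 pent-3-yn-1-ol
Product: 24 pent-3-ynal
Conditions: Dess–Martin periodinane, NaHCO3, CH2Cl2, 0 °C; solution used at once
Reagents that add atoms: none
Why: Dess–Martin oxidation gives the β,γ-ynal under conditions mild enough to avoid isomerisation to the allenal.

**Step 16**
Reactants: 22 bromomethyl butenolide; 24 pent-3-ynal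
Product: 26 seco diyne epoxy lactone with free C14 hydroxyl, via allylindium dibromide 25 (not isolated)
Conditions: In powder, THF/H2O, rt
Reagents that add atoms: none
Why: Indium-mediated Barbier allylation should form C1–C14 by SE2′ attack through C1 on the face anti to the C2 substituent (trans lactone), and a Zimmerman–Traxler chair with the ring-locked E-type allyl unit should give the anti C1/C14 relationship, that is 14S.

**Step 17**
Reactants: 26 seco diyne alcohol
Product: 27 seco diyne C14 triethylsilyl ether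
Conditions: TESOTf, 2,6-lutidine, CH2Cl2, −78 °C
Reagents that add atoms: triethylsilyl triflate CC[Si](CC)(CC)OS(=O)(=O)C(F)(F)F
Why: Silylation with a non-nucleophilic base masks the only protic group, which could otherwise exchange with the silanolate ligands of the metathesis catalyst, and does not add to the methylene lactone.

**Step 18**
Reactants: 27 seco diyne C14 triethylsilyl ether
Product: 28 20-nor-11,12-didehydro cycloalkyne C14 triethylsilyl ether
Conditions: Mo(≡CC6H4OMe-4)(OSiPh3)3 (cat.), 5 Å MS, toluene, 2 mM, 80 °C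
Reagents that add atoms: none
Why: The molybdenum alkylidyne adds to one 2-butynyl terminus by [2+2] cycloaddition to a molybdacyclobutadiene, cycloreversion expels 2-butyne, and the substrate-bound alkylidyne repeats the sequence with the second terminus to form C11≡C12; the closest known reaction type is ring-closing alkyne metathesis of methyl-capped diynes to 14-membered cycloalkynes with silanolate-ligated molybdenum alkylidynes. The one ring formed is the 14-membered carbocycle, closed by macrocyclisation with the new triple bond endocyclic, a ring size that accommodates the four collinear atoms C10–C13. No stereocentre is created and no alkene geometry is at stake, since the alkene is written in afterwards by trans addition. The step needs ring closure to win over oligomerisation and needs reaction at the two alkynes only: high dilution and capture of 2-butyne by the molecular sieves should secure the first, helped by the turn that the trans-fused lactone and the epoxide impose on the chain, and the alkylidyne is inert towards the C7=C8 alkene, the methylene lactone and the epoxide. The triethylsilyl ether keeps the hydroxyl away from the catalyst.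

**Step 19**
Reactants: 28 cycloalkyne triethylsilyl ether
Product: 29 20-nor-11,12-didehydro cycloalkyne C14 alcohol
Conditions: HF·pyridine, pyridine, THF, 0 °C
Reagents that add atoms: none
Why: Buffered fluoride desilylation frees the C14 hydroxyl without opening the epoxide or adding to the methylene lactone.

**Step 20**
Reactants: 29 cycloalkyne alcohol
Product: 30 (11Z)-12-(tributylstannyl) alkene alcohol
Conditions: [Cp*RuCl]4 (cat.), Bu3SnH, CH2Cl2, rt
Reagents that add atoms: tributyltin hydride CCCC[SnH](CCCC)CCCC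
Why: In the hydroxyl-directed ruthenium-catalysed trans-hydrostannation the C14 hydroxyl hydrogen-bonds to the chloride on ruthenium, so tin should end on the proximal carbon C12 and hydrogen on C11 from the opposite face, fixing the ring geometry of the future 11E alkene.

**Step 21**
Reactants: 30 alkenylstannane
Product: 31 14-deacetyl target (C14 alcohol with C20 methyl)
Conditions: Pd(PPh3)4, Cu(O2CC4H3S) (copper thiophene-2-carboxylate), [Ph2PO2][NBu4], MeI, DMF, rt
Reagents that add atoms: iodomethane CI
Why: Copper-assisted Stille–Migita methylation replaces tin by methyl with retention of alkene geometry, the phosphinate trapping the tin residue, and tolerates the free hydroxyl.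

**Step 22**
Reactants: 31 C14 alcohol
Product: 32 CNP0294029.1
Conditions: Ac2O, pyridine, DMAP (cat.), CH2Cl2, 0 °C to rt
Reagents that add atoms: acetic anhydride CC(=O)OC(C)=O
Why: Standard acylation of the secondary alcohol completes the target and removes the possibility of lactone migration to O14.

**Compound list**

1 | geraniol, (2E)-3,7-dimethylocta-2,6-dien-1-ol | CC(C)=CCC/C(C)=C/CO | starting material
2 | tert-butyl{[(2E)-3,7-dimethylocta-2,6-dien-1-yl]oxy}dimethylsilane | CC(C)=CCC/C(C)=C/CO[Si](C)(C)C(C)(C)C | intermediate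
3 | (2E,6E)-8-[(tert-butyldimethylsilyl)oxy]-2,6-dimethylocta-2,6-dien-1-ol | OC/C(C)=C/CC/C(C)=C/CO[Si](C)(C)C(C)(C)C | intermediate
4 | {[(2E,6E)-8-bromo-3,7-dimethylocta-2,6-dien-1-yl]oxy}(tert-butyl)dimethylsilane | BrC/C(C)=C/CC/C(C)=C/CO[Si](C)(C)C(C)(C)C | intermediate
5 | 1-(trimethylsilyl)propyne | CC#C[Si](C)(C)C | starting material
6 | 3-lithio-1-(trimethylsilyl)propyne (not isolated) | [Li]CC#C[Si](C)(C)C | intermediate
7 | tert-butyl{[(2E,6E)-3,7-dimethyl-11-(trimethylsilyl)undeca-2,6-dien-10-yn-1-yl]oxy}dimethylsilane | C[Si](C)(C)C#CCC/C(C)=C/CC/C(C)=C/CO[Si](C)(C)C(C)(C)C | intermediate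
8 | lithium (5E,9E)-11-[(tert-butyldimethylsilyl)oxy]-5,9-dimethylundeca-5,9-dien-1-ynide (not isolated) | [Li]C#CCC/C(C)=C/CC/C(C)=C/CO[Si](C)(C)C(C)(C)C | intermediate
9 | tert-butyl{[(2E,6E)-3,7-dimethyldodeca-2,6-dien-10-yn-1-yl]oxy}dimethylsilane | CC#CCC/C(C)=C/CC/C(C)=C/CO[Si](C)(C)C(C)(C)C | intermediate
10 | (2E,6E)-3,7-dimethyldodeca-2,6-dien-10-yn-1-ol | CC#CCC/C(C)=C/CC/C(C)=C/CO | intermediate
11 | {(2R,3R)-3-methyl-3-[(3E)-4-methylnon-3-en-7-yn-1-yl]oxiran-2-yl}methanol | OC[C@H]1O[C@]1(C)CC/C=C(C)/CCC#CC | intermediate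
12 | (2S,3R)-3-methyl-3-[(3E)-4-methylnon-3-en-7-yn-1-yl]oxirane-2-carbaldehyde | O=C[C@H]1O[C@]1(C)CC/C=C(C)/CCC#CC | intermediate
13 | ethyl propiolate | C#CC(=O)OCC | starting material
14 | lithium ethyl propiolate, ethyl 3-lithioprop-2-ynoate (not isolated) | [Li]C#CC(=O)OCC | intermediate
15 | ethyl 4-hydroxy-4-{(2R,3R)-3-methyl-3-[(3E)-4-methylnon-3-en-7-yn-1-yl]oxiran-2-yl}but-2-ynoate, C4 epimers | CCOC(=O)C#CC(O)[C@H]1O[C@]1(C)CC/C=C(C)/CCC#CC | intermediate
16 | ethyl 4-{(2S,3R)-3-methyl-3-[(3E)-4-methylnon-3-en-7-yn-1-yl]oxiran-2-yl}-4-oxobut-2-ynoate | CCOC(=O)C#CC(=O)[C@H]1O[C@]1(C)CC/C=C(C)/CCC#CC | intermediate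
17 | ethyl (4S)-4-hydroxy-4-{(2R,3R)-3-methyl-3-[(3E)-4-methylnon-3-en-7-yn-1-yl]oxiran-2-yl}but-2-ynoate | CCOC(=O)C#C[C@H](O)[C@H]1O[C@]1(C)CC/C=C(C)/CCC#CC | intermediate
18 | ethyl (2E,4S)-4-hydroxy-4-{(2R,3R)-3-methyl-3-[(3E)-4-methylnon-3-en-7-yn-1-yl]oxiran-2-yl}-2-(tributylstannyl)but-2-enoate (not isolated) | CCOC(=O)/C([Sn](CCCC)(CCCC)CCCC)=C\[C@H](O)[C@H]1O[C@]1(C)CC/C=C(C)/CCC#CC | intermediate
19 | (5S)-5-{(2R,3R)-3-methyl-3-[(3E)-4-methylnon-3-en-7-yn-1-yl]oxiran-2-yl}-3-(tributylstannyl)furan-2(5H)-one (not isolated) | O=C1O[C@H]([C@H]2O[C@]2(C)CC/C=C(C)/CCC#CC)C=C1[Sn](CCCC)(CCCC)CCCC | intermediate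
20 | (5S)-3-iodo-5-{(2R,3R)-3-methyl-3-[(3E)-4-methylnon-3-en-7-yn-1-yl]oxiran-2-yl}furan-2(5H)-one | O=C1O[C@H]([C@H]2O[C@]2(C)CC/C=C(C)/CCC#CC)C=C1I | intermediate
21 | (5S)-3-(hydroxymethyl)-5-{(2R,3R)-3-methyl-3-[(3E)-4-methylnon-3-en-7-yn-1-yl]oxiran-2-yl}furan-2(5H)-one | O=C1O[C@H]([C@H]2O[C@]2(C)CC/C=C(C)/CCC#CC)C=C1CO | intermediate
22 | (5S)-3-(bromomethyl)-5-{(2R,3R)-3-methyl-3-[(3E)-4-methylnon-3-en-7-yn-1-yl]oxiran-2-yl}furan-2(5H)-one | O=C1O[C@H]([C@H]2O[C@]2(C)CC/C=C(C)/CCC#CC)C=C1CBr | intermediate
23 | pent-3-yn-1-ol | CC#CCCO | starting material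
24 | pent-3-ynal | CC#CCC=O | intermediate
25 | allylindium dibromide derived from 22, indium on the former bromomethyl carbon (not isolated) | O=C1O[C@H]([C@H]2O[C@]2(C)CC/C=C(C)/CCC#CC)C=C1C[In](Br)Br | intermediate
26 | (4R,5S)-4-[(1S)-1-hydroxypent-3-yn-1-yl]-3-methylidene-5-{(2R,3R)-3-methyl-3-[(3E)-4-methylnon-3-en-7-yn-1-yl]oxiran-2-yl}oxolan-2-one | C=C1C(=O)O[C@H]([C@H]2O[C@]2(C)CC/C=C(C)/CCC#CC)[C@H]1[C@@H](O)CC#CC | intermediate
27 | triethylsilyl ether of 26 at O14, (4S,5S,1′S) by CIP with unchanged geometry | C=C1C(=O)O[C@H]([C@H]2O[C@]2(C)CC/C=C(C)/CCC#CC)[C@H]1[C@@H](O[Si](CC)(CC)CC)CC#CC | intermediate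
28 | 14-O-triethylsilyl ether of 29 | C=C1C(=O)O[C@H]2[C@H]1[C@@H](O[Si](CC)(CC)CC)CC#CCC/C(C)=C/CC[C@@]1(C)O[C@H]21 | intermediate
29 | (1R,2S,3R,4R,14S,7E)-3,4-epoxy-14-hydroxy-20-norcembra-7,15(17)-dien-11-yn-16,2-olide | C=C1C(=O)O[C@H]2[C@H]1[C@@H](O)CC#CCC/C(C)=C/CC[C@@]1(C)O[C@H]21 | intermediate
30 | (1R,2S,3R,4R,14S,7E,11Z)-3,4-epoxy-14-hydroxy-12-(tributylstannyl)-20-norcembra-7,11,15(17)-trien-16,2-olide | C=C1C(=O)O[C@H]2[C@H]1[C@@H](O)C/C([Sn](CCCC)(CCCC)CCCC)=C/CC/C(C)=C/CC[C@@]1(C)O[C@H]21 | intermediate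
31 | (1R,2S,3R,4R,14S,7E,11E)-3,4-epoxy-14-hydroxycembra-7,11,15(17)-trien-16,2-olide | C=C1C(=O)O[C@H]2[C@H]1[C@@H](O)C/C(C)=C/CC/C(C)=C/CC[C@@]1(C)O[C@H]21 | intermediate
32 | CNP0294029.1, (1R,2S,3R,4R,14S,7E,11E)-14-acetoxy-3,4-epoxycembra-7,11,15(17)-trien-16,2-olide | C=C1C(=O)O[C@H]2[C@H]1[C@@H](OC(C)=O)C/C(C)=C/CC/C(C)=C/CC[C@@]1(C)O[C@H]21 | target

**Step count.** 22 steps in total. The longest linear sequence is 21 steps (steps 1–14 and 16–22 from geraniol); step 15 is a one-step side branch.

**Steps most likely to fail**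

Step 18 (ring-closing alkyne metathesis). Intermolecular metathesis may outrun ring closure and give cyclodimers and oligomers, because the lactone and epoxide stiffen the chain, and the alkylidyne may be consumed by the Lewis-basic epoxide. The fallback reverses the order of the two unions: C11≡C12 is made intermolecularly and the ring is closed at C1–C14. It sets out from 21. Silylation (TBSCl, imidazole) gives the tert-butyldimethylsilyl ether F1. Alkyne cross-metathesis of F1 with an excess of triethyl(pent-3-yn-1-yloxy)silane F2 (from 23, TESCl, imidazole) under the same molybdenum alkylidyne gives the bis-silyl ether F3. Swern conditions oxidise the primary triethylsilyl ether directly to the ynal F4. HF·pyridine frees the allylic alcohol F5, and CBr4/PPh3 gives the bromo aldehyde F6. Slow addition of F6 to CrCl2 in THF (intramolecular Nozaki–Hiyama allylation through a chair transition state) closes the 14-membered ring and comes back to the route at 29.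

Step 20 (trans-hydrostannation). Regiocontrol may erode, with tin delivered to C11 as well as C12, because the hydrogen bond from a homopropargylic hydroxyl to the Ru–Cl unit is longer and weaker than from a propargylic one; tin hydride may also add to the methylene lactone. The fallback delivers the metalloid intramolecularly and sets out from 29. Chlorodiisopropylsilane and Et3N give the diisopropylsilyl ether F7. Intramolecular anti-hydrosilylation with [RuCl2(C6H6)]2 (5-exo-dig) gives the oxasilolane F8, in which silicon can only sit on C12. Iododesilylation with N-iodosuccinimide in hexafluoro-2-propanol, then HF·pyridine, gives the alkenyl iodide F9. Negishi coupling of F9 with MeZnCl and Pd(PPh3)4 comes back to the route at 31.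

Step 16 (indium allylation). Control of the aldehyde face may be lost through a boat or open transition state in water, giving the C14 epimer, and the ynal may isomerise to the allenal before it is captured. The fallback corrects C14 after the event and sets out from 22 and 24. The allylation then gives mainly the C14-epimeric alcohol F10, which is separated. Mitsunobu reaction with formic acid (PPh3, diisopropyl azodicarboxylate) gives the inverted formate F11. KHCO3 in methanol removes the formate without touching the lactone and comes back to the route at 26.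

**Further compounds**

F1 | step 18 | (5S)-3-{[(tert-butyldimethylsilyl)oxy]methyl}-5-{(2R,3R)-3-methyl-3-[(3E)-4-methylnon-3-en-7-yn-1-yl]oxiran-2-yl}furan-2(5H)-one | O=C1O[C@H]([C@H]2O[C@]2(C)CC/C=C(C)/CCC#CC)C=C1CO[Si](C)(C)C(C)(C)C
F2 | step 18 | triethyl(pent-3-yn-1-yloxy)silane | CC#CCCO[Si](CC)(CC)CC
F3 | step 18 | (5S)-3-{[(tert-butyldimethylsilyl)oxy]methyl}-5-{(2R,3R)-3-methyl-3-[(3E)-4-methyl-10-(triethylsilyloxy)dec-3-en-7-yn-1-yl]oxiran-2-yl}furan-2(5H)-one | O=C1O[C@H]([C@H]2O[C@]2(C)CC/C=C(C)/CCC#CCCO[Si](CC)(CC)CC)C=C1CO[Si](C)(C)C(C)(C)C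
F4 | step 18 | (5S)-3-{[(tert-butyldimethylsilyl)oxy]methyl}-5-{(2R,3R)-3-methyl-3-[(3E)-4-methyl-10-oxodec-3-en-7-yn-1-yl]oxiran-2-yl}furan-2(5H)-one | O=C1O[C@H]([C@H]2O[C@]2(C)CC/C=C(C)/CCC#CCC=O)C=C1CO[Si](C)(C)C(C)(C)C
F5 | step 18 | (5S)-3-(hydroxymethyl)-5-{(2R,3R)-3-methyl-3-[(3E)-4-methyl-10-oxodec-3-en-7-yn-1-yl]oxiran-2-yl}furan-2(5H)-one | O=C1O[C@H]([C@H]2O[C@]2(C)CC/C=C(C)/CCC#CCC=O)C=C1CO
F6 | step 18 | (5S)-3-(bromomethyl)-5-{(2R,3R)-3-methyl-3-[(3E)-4-methyl-10-oxodec-3-en-7-yn-1-yl]oxiran-2-yl}furan-2(5H)-one | O=C1O[C@H]([C@H]2O[C@]2(C)CC/C=C(C)/CCC#CCC=O)C=C1CBr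
F7 | step 20 | 14-O-(diisopropylsilyl) ether of 29 | C=C1C(=O)O[C@H]2[C@H]1[C@@H](O[SiH](C(C)C)C(C)C)CC#CCC/C(C)=C/CC[C@@]1(C)O[C@H]21
F8 | step 20 | cyclic O14,C12-(diisopropylsilanediyl) derivative of the (7E,11Z)-alkene, a 1-oxa-2-silolane spanning O14, C14, C13 and C12 | C=C1C(=O)O[C@H]2[C@H]1[C@H]3O[Si](C(C)C)(C(C)C)/C(C3)=C\CC/C(C)=C/CC[C@@]1(C)O[C@H]21
F9 | step 20 | (1R,2S,3R,4R,14S,7E,11Z)-3,4-epoxy-14-hydroxy-12-iodo-20-norcembra-7,11,15(17)-trien-16,2-olide | C=C1C(=O)O[C@H]2[C@H]1[C@@H](O)C/C(I)=C/CC/C(C)=C/CC[C@@]1(C)O[C@H]21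
F10 | step 16 | C14 epimer of 26, (4R,5S)-4-[(1R)-1-hydroxypent-3-yn-1-yl] isomer | C=C1C(=O)O[C@H]([C@H]2O[C@]2(C)CC/C=C(C)/CCC#CC)[C@H]1[C@H](O)CC#CC
F11 | step 16 | formate ester of 26 at O14, (1′S) | C=C1C(=O)O[C@H]([C@H]2O[C@]2(C)CC/C=C(C)/CCC#CC)[C@H]1[C@@H](OC=O)CC#CC
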